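**Retrosynthetic overview**
1. Target ⇒ late C8–O acylation of the epoxy macrolactone with (2E,4R)-2,4-dimethylhex-2-enoic acid (from an Evans methylation and a Wittig olefination); oxirane ⇒ hydroxyl-directed Sharpless epoxidation of the macrocyclic (E)-C5=C6 allylic alcohol.
2. Ten-membered lactone ⇒ Yamaguchi macrolactonisation (C1 acid onto C9–OH) of an (E)-olefinic seco acid.
3. Key C5–C6 bond ⇒ intermolecular aldol of the lithium enolate of methyl ketone fragment B (C6–C14) with aldehyde fragment A (C1–C5), then dehydration to the (E)-enone and chelation-controlled reduction (C7).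
4. Fragment A ⇒ crossed Claisen condensation of methyl acetate with a D-glycerate ester, then Noyori hydrogenation (C3). Fragment B ⇒ Sharpless epoxidation of (E)-oct-2-en-1-ol and C3-selective epoxide opening (C8, C9).
5. Ring order: ten-membered lactone first, oxirane second.

Assumption/convention: TBS = tert-butyldimethylsilyl, TES = triethylsilyl, PMB = 4-methoxybenzyl; locants C1–C14 follow the seco-acid chain (C1 = lactone carbonyl, C9 = carbinol carbon bearing the pentyl group), also in the "-9-olide" names; CIP descriptors are those of each individual compound.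

**Fragment A (C1–C5)**

Step 1
Reactants: 1 methyl (4R)-2,2-dimethyl-1,3-dioxolane-4-carboxylate
Product: 2 methyl (2R)-2,3-dihydroxypropanoate
Conditions: Dowex 50W (H+ form), MeOH, rt
Reagents that add atoms: none
Why: Acid-catalysed acetonide methanolysis (transketalisation) frees the diol without touching the ester or the stereocentre that becomes C4.

Step 2
Reactants: 2 methyl (2R)-2,3-dihydroxypropanoate
Product: 3 methyl (2R)-2,3-bis(TBSO)propanoate
Conditions: TBSCl, imidazole, DMF, rt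
Reagents that add atoms: tert-butyldimethylsilyl chloride CC(C)(C)[Si](C)(C)Cl
Why: Standard silyl ether formation on both hydroxyls; no stereocentre is touched.

Step 3
Reactants: 3 methyl (2R)-2,3-bis(TBSO)propanoate; 4 methyl acetate
Product: 6 methyl (4R)-4,5-bis(TBSO)-3-oxopentanoate, via lithium enolate of methyl acetate 5 (not isolated)
Conditions: 4, LiN(iPr)2 (3 equiv each), THF, −78 °C; then 3, −78 → −30 °C; aq. NH4Cl
Reagents that add atoms: none
Why: Crossed Claisen condensation: the α-silyloxy ester is an activated acceptor for lithio methyl acetate, and the product is shielded from over-addition as its enolate, so the C4 centre is not epimerised.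

Step 4
Reactants: 6 methyl (4R)-4,5-bis(TBSO)-3-oxopentanoate
Product: 7 methyl (3R,4R)-4,5-bis(TBSO)-3-hydroxypentanoate
Conditions: H2 (10 atm), RuCl2[(S)-BINAP] (1 mol %), MeOH, 40 °C
Reagents that add atoms: none
Why: Noyori asymmetric hydrogenation of the β-keto ester; the (S)-BINAP catalyst sets C3 as R (3,4-syn), in the same sense as the Felkin preference of the α-silyloxy ketone.

Step 5
Reactants: 7 methyl (3R,4R)-4,5-bis(TBSO)-3-hydroxypentanoate
Product: 8 methyl (3R,4R)-3,4,5-tris(TBSO)pentanoate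
Conditions: TBSOTf, 2,6-lutidine, CH2Cl2, −78 → 0 °C
Reagents that add atoms: tert-butyldimethylsilyl triflate CC(C)(C)[Si](C)(C)OS(=O)(=O)C(F)(F)F
Why: Silylation of the hindered β-hydroxyl with the silyl triflate under non-nucleophilic base avoids retro-aldol or elimination.

Step 6
Reactants: 8 methyl (3R,4R)-3,4,5-tris(TBSO)pentanoate
Product: 9 methyl (3R,4R)-3,4-bis(TBSO)-5-hydroxypentanoate
Conditions: HF·pyridine, pyridine, THF, 0 °C
Reagents that add atoms: none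
Why: Selective desilylation: the primary TBS ether is cleaved much faster than the two hindered secondary ones under buffered fluoride.

Step 7
Reactants: 9 methyl (3R,4R)-3,4-bis(TBSO)-5-hydroxypentanoate
Product: 10 methyl (3R,4S)-3,4-bis(TBSO)-5-oxopentanoate (fragment A)
Conditions: Dess–Martin periodinane, NaHCO3, CH2Cl2, 0 °C → rt; used crude
Reagents that add atoms: none
Why: Buffered Dess–Martin oxidation gives the α-silyloxy aldehyde without epimerisation or over-oxidation.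

**Fragment B (C6–C14)**

Step 8
Reactants: 11 (E)-oct-2-en-1-ol
Product: 12 [(2S,3S)-3-pentyloxiran-2-yl]methanol
Conditions: Ti(OiPr)4 (5 mol %), L-(+)-diisopropyl tartrate (6 mol %), t-BuOOH, 4 Å MS, CH2Cl2, −20 °C
Reagents that add atoms: tert-butyl hydroperoxide CC(C)(C)OO
Why: Sharpless asymmetric epoxidation of a primary (E)-allylic alcohol; the L-(+)-tartrate ligand sets both oxirane centres as (2S,3S).

Step 9
Reactants: 12 [(2S,3S)-3-pentyloxiran-2-yl]methanol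
Product: 13 (2S,3R)-1,2-dihydroxyoctan-3-yl benzoate
Conditions: Ti(OiPr)4 (1.5 equiv), PhCO2H, CH2Cl2, rt
Reagents that add atoms: benzoic acid OC(=O)c1ccccc1
Why: Sharpless Ti(OiPr)4-mediated opening of the 2,3-epoxy alcohol occurs at C3 with inversion, giving the 8,9-anti diol pattern with C9–O already differentiated.

Step 10
Reactants: 13 (2S,3R)-1,2-dihydroxyoctan-3-yl benzoate
Product: 14 (1R)-1-[(4S)-2-(4-methoxyphenyl)-1,3-dioxolan-4-yl]hexyl benzoate (acetal epimers)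
Conditions: 4-MeOC6H4CH(OMe)2, PPTS (cat.), CH2Cl2, rt
Reagents that add atoms: 4-methoxybenzaldehyde dimethyl acetal COC(OC)c1ccc(OC)cc1
Why: Acid-catalysed transacetalisation ties the free 1,2-diol into a p-methoxybenzylidene acetal while the benzoate keeps C9–O out of play.

Step 11
Reactants: 14 (1R)-1-[(4S)-2-(4-methoxyphenyl)-1,3-dioxolan-4-yl]hexyl benzoate
Product: 15 (1R)-1-[(4S)-2-(4-methoxyphenyl)-1,3-dioxolan-4-yl]hexan-1-ol
Conditions: K2CO3, MeOH, rt
Reagents that add atoms: none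
Why: Base-catalysed methanolysis (transesterification) removes the benzoate; the acetal is base-stable.

Step 12
Reactants: 15 (1R)-1-[(4S)-2-(4-methoxyphenyl)-1,3-dioxolan-4-yl]hexan-1-ol
Product: 16 triethyl{(1R)-1-[(4S)-2-(4-methoxyphenyl)-1,3-dioxolan-4-yl]hexyloxy}silane
Conditions: TESCl, imidazole, CH2Cl2, 0 °C
Reagents that add atoms: chlorotriethylsilane CC[Si](CC)(CC)Cl
Why: Silylation gives a C9 ether that does not chelate, is a poor leaving group, and is later removable in the presence of TBS ethers.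

Step 13
Reactants: 16 triethyl{(1R)-1-[(4S)-2-(4-methoxyphenyl)-1,3-dioxolan-4-yl]hexyloxy}silane
Product: 17 (2S,3R)-2-(PMBO)-3-(TESO)octan-1-ol
Conditions: iBu2AlH, CH2Cl2, −78 → 0 °C
Reagents that add atoms: none
Why: Regioselective reductive opening of the p-methoxybenzylidene acetal: aluminium binds the less hindered primary oxygen, so the PMB group stays on the secondary C8 oxygen.

Step 14
Reactants: 17 (2S,3R)-2-(PMBO)-3-(TESO)octan-1-ol
Product: 18 (2R,3R)-2-(PMBO)-3-(TESO)octanal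
Conditions: Dess–Martin periodinane, NaHCO3, CH2Cl2, 0 °C
Reagents that add atoms: none
Why: Buffered Dess–Martin oxidation of the primary alcohol without epimerising the α-alkoxy centre.

Step 15
Reactants: 18 (2R,3R)-2-(PMBO)-3-(TESO)octanal
Product: 19 (3S,4R)-3-(PMBO)-4-(TESO)nonan-2-ol (C2 epimers)
Conditions: MeMgBr, Et2O, −78 °C
Reagents that add atoms: methylmagnesium bromide C[Mg]Br
Why: Grignard addition installs C6; the new carbinol configuration is irrelevant because it is oxidised in the next step.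

Step 16
Reactants: 19 (3S,4R)-3-(PMBO)-4-(TESO)nonan-2-ol
Product: 20 (3R,4R)-3-(PMBO)-4-(TESO)nonan-2-one (fragment B)
Conditions: Dess–Martin periodinane, NaHCO3, CH2Cl2, rt
Reagents that add atoms: none
Why: Dess–Martin oxidation converges both epimers to the methyl ketone under non-epimerising conditions.

**Side-chain acid**

Step 17
Reactants: 21 (4R)-4-benzyl-1,3-oxazolidin-2-one; 22 butanoyl chloride
Product: 24 (4R)-4-benzyl-3-butanoyl-1,3-oxazolidin-2-one, via N-lithio oxazolidinone 23 (not isolated)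
Conditions: n-BuLi, THF, −78 °C; then 22
Reagents that add atoms: none
Why: N-acylation of the lithiated Evans auxiliary with the acid chloride is clean and quantitative.

Step 18
Reactants: 24 (4R)-4-benzyl-3-butanoyl-1,3-oxazolidin-2-one
Product: 26 (4R)-4-benzyl-3-[(2R)-2-methylbutanoyl]-1,3-oxazolidin-2-one, via sodium Z-enolate 25 (not isolated)
Conditions: NaN(SiMe3)2, THF, −78 °C; MeI
Reagents that add atoms: iodomethane CI
Why: Evans asymmetric alkylation: the chelated Z-enolate is methylated on the face away from the benzyl group, setting the (R) centre of the side chain.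

Step 19
Reactants: 26 (4R)-4-benzyl-3-[(2R)-2-methylbutanoyl]-1,3-oxazolidin-2-one
Product: 27 (2R)-2-methylbutan-1-ol
Conditions: LiBH4, MeOH (1 equiv), Et2O, 0 °C; careful distillation
Reagents that add atoms: none
Why: Reductive cleavage of the imide releases the alcohol without epimerisation and returns the auxiliary.

Step 20
Reactants: 27 (2R)-2-methylbutan-1-ol; 28 ethyl 2-(triphenylphosphoranylidene)propanoate
Product: 30 ethyl (2E,4R)-2,4-dimethylhex-2-enoate, via (2R)-2-methylbutanal 29 (not isolated)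
Conditions: PhI(OAc)2, TEMPO (10 mol %), CH2Cl2, rt; then 28, rt
Reagents that add atoms: none
Why: One-pot oxidation–Wittig olefination: the volatile, epimerisable aldehyde is trapped in situ, and the stabilised α-methyl ylide gives the (E)-trisubstituted enoate.

Step 21
Reactants: 30 ethyl (2E,4R)-2,4-dimethylhex-2-enoate
Product: 31 (2E,4R)-2,4-dimethylhex-2-enoic acid
Conditions: LiOH, THF/MeOH/H2O, 40 °C; then 1 M HCl
Reagents that add atoms: lithium hydroxide [Li+].[OH-]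
Why: Saponification of the hindered enoate; the γ-stereocentre is not acidic under these conditions.

**Fragment union and endgame**

Step 22
Reactants: 20 (3R,4R)-3-(PMBO)-4-(TESO)nonan-2-one; 10 methyl (3R,4S)-3,4-bis(TBSO)-5-oxopentanoate
Product: 33 methyl (3R,4R,8R,9R)-3,4-bis(TBSO)-5-hydroxy-7-oxo-8-(PMBO)-9-(TESO)tetradecanoate (C5 epimers), via lithium enolate 32 (not isolated)
Conditions: LiN(iPr)2, THF, −78 °C; then 10, −78 °C; aq. NH4Cl at −78 °C
Reagents that add atoms: none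
Why: Intermolecular aldol addition: kinetic deprotonation at the methyl group gives an enolate that adds to the aldehyde (not the ester) at −78 °C, forming the C5–C6 bond; the C5 carbinol configuration is irrelevant because it is eliminated next.

Step 23
Reactants: 33 methyl (3R,4R,8R,9R)-3,4-bis(TBSO)-5-hydroxy-7-oxo-8-(PMBO)-9-(TESO)tetradecanoate
Product: 35 methyl (3R,4R,5E,8R,9R)-3,4-bis(TBSO)-7-oxo-8-(PMBO)-9-(TESO)tetradec-5-enoate, via C5 mesylate 34 (not isolated)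
Conditions: MsCl, Et3N (5 equiv), CH2Cl2, 0 °C → rt
Reagents that add atoms: none
Why: Mesylation followed by E1cB elimination of the β-mesyloxy ketone gives the thermodynamically favoured (E)-enone and completes the aldol condensation.

Step 24
Reactants: 35 methyl (3R,4R,5E,8R,9R)-3,4-bis(TBSO)-7-oxo-8-(PMBO)-9-(TESO)tetradec-5-enoate
Product: 36 methyl (3R,4R,5E,7S,8S,9R)-3,4-bis(TBSO)-7-hydroxy-8-(PMBO)-9-(TESO)tetradec-5-enoate
Conditions: Zn(BH4)2, Et2O, −30 °C
Reagents that add atoms: none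
Why: Cram-chelate 1,2-reduction: zinc bridges the C7 carbonyl and the C8 OPMB oxygen, and hydride adds anti to the C9 chain to give the 7,8-anti (7S) allylic alcohol; the ester and the silyl ethers are inert.

Step 25
Reactants: 36 methyl (3R,4R,5E,7S,8S,9R)-3,4-bis(TBSO)-7-hydroxy-8-(PMBO)-9-(TESO)tetradec-5-enoate
Product: 37 methyl (3R,4R,5E,7S,8R,9R)-3,4-bis(TBSO)-7,9-dihydroxy-8-(PMBO)tetradec-5-enoate
Conditions: PPTS, MeOH/CH2Cl2, 0 °C
Reagents that add atoms: none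
Why: Selective acid-catalysed methanolysis: the secondary TES ether is cleaved far faster than the secondary TBS ethers.

Step 26
Reactants: 37 methyl (3R,4R,5E,7S,8R,9R)-3,4-bis(TBSO)-7,9-dihydroxy-8-(PMBO)tetradec-5-enoate
Product: 38 (3R,4R,5E,7S,8R,9R)-3,4-bis(TBSO)-7,9-dihydroxy-8-(PMBO)tetradec-5-enoic acid
Conditions: LiOH, THF/MeOH/H2O, 0 °C → rt; dilute HCl to pH 4 at 0 °C
Reagents that add atoms: lithium hydroxide [Li+].[OH-]
Why: Saponification of the methyl ester; the β-silyloxy group is a poor leaving group, so elimination does not compete.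

Step 27
Reactants: 38 (3R,4R,5E,7S,8R,9R)-3,4-bis(TBSO)-7,9-dihydroxy-8-(PMBO)tetradec-5-enoic acid
Product: 40 (3R,4R,5E,7S,8S,9R)-3,4-bis(TBSO)-7-hydroxy-8-(PMBO)tetradec-5-en-9-olide, via Yamaguchi mixed anhydride 39 (not isolated)
Conditions: 2,4,6-Cl3C6H2COCl, Et3N, THF, rt; then slow addition to DMAP, toluene, 80 °C (1 mM)
Reagents that add atoms: none
Why: Yamaguchi macrolactonisation under high dilution; only C9–OH can close, because acylation of C7–OH would put the (E)-alkene into an eight-membered ring.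

Step 28
Reactants: 40 (3R,4R,5E,7S,8S,9R)-3,4-bis(TBSO)-7-hydroxy-8-(PMBO)tetradec-5-en-9-olide
Product: 41 (3R,4R,5S,6R,7R,8S,9R)-5,6-epoxy-3,4-bis(TBSO)-7-hydroxy-8-(PMBO)tetradecan-9-olide
Conditions: Ti(OiPr)4 (1.2 equiv), D-(−)-diisopropyl tartrate (1.5 equiv), t-BuOOH, 4 Å MS, CH2Cl2, −20 °C
Reagents that add atoms: tert-butyl hydroperoxide CC(C)(C)OO
Why: Sharpless asymmetric epoxidation directed by the only free hydroxyl (C7): the D-(−)-tartrate and the (7S)-carbinol form the matched pair, giving the trans-oxirane anti (erythro) to C7–OH, which is the C5/C6 configuration of the target.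

Step 29
Reactants: 41 (3R,4R,5S,6R,7R,8S,9R)-5,6-epoxy-3,4-bis(TBSO)-7-hydroxy-8-(PMBO)tetradecan-9-olide
Product: 42 (3R,4R,5S,6S,7R,8R,9R)-5,6-epoxy-3,4,7-tris(TBSO)-8-(PMBO)tetradecan-9-olide
Conditions: TBSOTf, 2,6-lutidine, CH2Cl2, −78 → 0 °C
Reagents that add atoms: tert-butyldimethylsilyl triflate CC(C)(C)[Si](C)(C)OS(=O)(=O)C(F)(F)F
Why: Silylation of the hindered epoxy alcohol under buffered, cold conditions masks C7–OH before C8 is unveiled.

Step 30
Reactants: 42 (3R,4R,5S,6S,7R,8R,9R)-5,6-epoxy-3,4,7-tris(TBSO)-8-(PMBO)tetradecan-9-olide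
Product: 43 (3R,4R,5S,6S,7R,8R,9R)-5,6-epoxy-8-hydroxy-3,4,7-tris(TBSO)tetradecan-9-olide
Conditions: DDQ, CH2Cl2/pH 7 phosphate buffer, 0 °C → rt
Reagents that add atoms: none
Why: Oxidative PMB ether cleavage under neutral conditions leaves the oxirane, lactone and silyl ethers intact.

Step 31
Reactants: 43 (3R,4R,5S,6S,7R,8R,9R)-5,6-epoxy-8-hydroxy-3,4,7-tris(TBSO)tetradecan-9-olide; 31 (2E,4R)-2,4-dimethylhex-2-enoic acid
Product: 45 (3R,4R,5S,6S,7S,8R,9R)-8-{[(2E,4R)-2,4-dimethylhex-2-enoyl]oxy}-5,6-epoxy-3,4,7-tris(TBSO)tetradecan-9-olide, via mixed anhydride 44 (not isolated)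
Conditions: 31, 2,4,6-Cl3C6H2COCl, Et3N, toluene, rt; then 43, DMAP, toluene, 40 °C
Reagents that add atoms: none
Why: Yamaguchi esterification acylates the hindered secondary C8–OH with the α-branched enoic acid without isomerising the alkene or touching the oxirane.

Step 32
Reactants: 45 (3R,4R,5S,6S,7S,8R,9R)-8-{[(2E,4R)-2,4-dimethylhex-2-enoyl]oxy}-5,6-epoxy-3,4,7-tris(TBSO)tetradecan-9-olide
Product: 46 (3R,4S,5R,6R,7S,8S,9R)-8-{[(2E,4R)-2,4-dimethylhex-2-enoyl]oxy}-5,6-epoxy-3,4,7-trihydroxytetradecan-9-olide (target, CNP0548321.2)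
Conditions: HF·pyridine, pyridine, THF, 0 °C → rt
Reagents that add atoms: none
Why: Global desilylation with pyridine-buffered fluoride is mild enough for the oxirane and both esters and avoids base-promoted acyl migration or Payne rearrangement.

**Compound list**
1 | methyl (4R)-2,2-dimethyl-1,3-dioxolane-4-carboxylate | COC(=O)[C@H]1COC(C)(C)O1 | starting material
2 | methyl (2R)-2,3-dihydroxypropanoate | COC(=O)[C@H](O)CO | intermediate
3 | methyl (2R)-2,3-bis(TBSO)propanoate | COC(=O)[C@H](O[Si](C)(C)C(C)(C)C)CO[Si](C)(C)C(C)(C)C | intermediate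
4 | methyl acetate | COC(C)=O | starting material
5 | lithium enolate of methyl acetate | [Li]OC(=C)OC | intermediate (not isolated)
6 | methyl (4R)-4,5-bis(TBSO)-3-oxopentanoate | COC(=O)CC(=O)[C@H](O[Si](C)(C)C(C)(C)C)CO[Si](C)(C)C(C)(C)C | intermediate
7 | methyl (3R,4R)-4,5-bis(TBSO)-3-hydroxypentanoate | COC(=O)C[C@@H](O)[C@H](O[Si](C)(C)C(C)(C)C)CO[Si](C)(C)C(C)(C)C | intermediate
8 | methyl (3R,4R)-3,4,5-tris(TBSO)pentanoate | COC(=O)C[C@@H](O[Si](C)(C)C(C)(C)C)[C@H](O[Si](C)(C)C(C)(C)C)CO[Si](C)(C)C(C)(C)C | intermediate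
9 | methyl (3R,4R)-3,4-bis(TBSO)-5-hydroxypentanoate | COC(=O)C[C@@H](O[Si](C)(C)C(C)(C)C)[C@H](O[Si](C)(C)C(C)(C)C)CO | intermediate
10 | methyl (3R,4S)-3,4-bis(TBSO)-5-oxopentanoate (fragment A) | COC(=O)C[C@@H](O[Si](C)(C)C(C)(C)C)[C@H](O[Si](C)(C)C(C)(C)C)C=O | intermediate
11 | (E)-oct-2-en-1-ol | CCCCC/C=C/CO | starting material
12 | [(2S,3S)-3-pentyloxiran-2-yl]methanol | OC[C@@H]1O[C@H]1CCCCC | intermediate
13 | (2S,3R)-1,2-dihydroxyoctan-3-yl benzoate | OC[C@H](O)[C@H](OC(=O)c1ccccc1)CCCCC | intermediate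
14 | (1R)-1-[(4S)-2-(4-methoxyphenyl)-1,3-dioxolan-4-yl]hexyl benzoate | COc1ccc(cc1)C1OC[C@H](O1)[C@H](OC(=O)c1ccccc1)CCCCC | intermediate
15 | (1R)-1-[(4S)-2-(4-methoxyphenyl)-1,3-dioxolan-4-yl]hexan-1-ol | COc1ccc(cc1)C1OC[C@H](O1)[C@H](O)CCCCC | intermediate
16 | triethyl{(1R)-1-[(4S)-2-(4-methoxyphenyl)-1,3-dioxolan-4-yl]hexyloxy}silane | COc1ccc(cc1)C1OC[C@H](O1)[C@H](O[Si](CC)(CC)CC)CCCCC | intermediate
17 | (2S,3R)-2-(PMBO)-3-(TESO)octan-1-ol | OC[C@H](OCc1ccc(OC)cc1)[C@H](O[Si](CC)(CC)CC)CCCCC | intermediate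
18 | (2R,3R)-2-(PMBO)-3-(TESO)octanal | O=C[C@H](OCc1ccc(OC)cc1)[C@H](O[Si](CC)(CC)CC)CCCCC | intermediate
19 | (3S,4R)-3-(PMBO)-4-(TESO)nonan-2-ol (C2 epimers) | CC(O)[C@H](OCc1ccc(OC)cc1)[C@H](O[Si](CC)(CC)CC)CCCCC | intermediate
20 | (3R,4R)-3-(PMBO)-4-(TESO)nonan-2-one (fragment B) | CC(=O)[C@H](OCc1ccc(OC)cc1)[C@H](O[Si](CC)(CC)CC)CCCCC | intermediate
21 | (4R)-4-benzyl-1,3-oxazolidin-2-one | O=C1OC[C@@H](Cc2ccccc2)N1 | starting material
22 | butanoyl chloride | CCCC(Cl)=O | starting material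
23 | N-lithio (4R)-4-benzyl-1,3-oxazolidin-2-one | [Li]N1C(=O)OC[C@H]1Cc1ccccc1 | intermediate (not isolated)
24 | (4R)-4-benzyl-3-butanoyl-1,3-oxazolidin-2-one | CCCC(=O)N1C(=O)OC[C@H]1Cc1ccccc1 | intermediate
25 | sodium Z-enolate of 24 | CC/C=C(\O[Na])N1C(=O)OC[C@H]1Cc1ccccc1 | intermediate (not isolated)
26 | (4R)-4-benzyl-3-[(2R)-2-methylbutanoyl]-1,3-oxazolidin-2-one | CC[C@@H](C)C(=O)N1C(=O)OC[C@H]1Cc1ccccc1 | intermediate
27 | (2R)-2-methylbutan-1-ol | CC[C@@H](C)CO | intermediate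
28 | ethyl 2-(triphenylphosphoranylidene)propanoate | CCOC(=O)C(C)=P(c1ccccc1)(c1ccccc1)c1ccccc1 | starting material
29 | (2R)-2-methylbutanal | CC[C@@H](C)C=O | intermediate (not isolated)
30 | ethyl (2E,4R)-2,4-dimethylhex-2-enoate | CCOC(=O)/C(C)=C/[C@H](C)CC | intermediate
31 | (2E,4R)-2,4-dimethylhex-2-enoic acid | OC(=O)/C(C)=C/[C@H](C)CC | intermediate
32 | lithium enolate of 20 (methyl side) | [Li]OC(=C)[C@H](OCc1ccc(OC)cc1)[C@H](O[Si](CC)(CC)CC)CCCCC | intermediate (not isolated)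
33 | methyl (3R,4R,8R,9R)-3,4-bis(TBSO)-5-hydroxy-7-oxo-8-(PMBO)-9-(TESO)tetradecanoate (C5 epimers) | COC(=O)C[C@@H](O[Si](C)(C)C(C)(C)C)[C@H](O[Si](C)(C)C(C)(C)C)C(O)CC(=O)[C@H](OCc1ccc(OC)cc1)[C@H](O[Si](CC)(CC)CC)CCCCC | intermediate
34 | C5 methanesulfonate of 33 | COC(=O)C[C@@H](O[Si](C)(C)C(C)(C)C)[C@H](O[Si](C)(C)C(C)(C)C)C(OS(C)(=O)=O)CC(=O)[C@H](OCc1ccc(OC)cc1)[C@H](O[Si](CC)(CC)CC)CCCCC | intermediate (not isolated)
35 | methyl (3R,4R,5E,8R,9R)-3,4-bis(TBSO)-7-oxo-8-(PMBO)-9-(TESO)tetradec-5-enoate | COC(=O)C[C@@H](O[Si](C)(C)C(C)(C)C)[C@H](O[Si](C)(C)C(C)(C)C)/C=C/C(=O)[C@H](OCc1ccc(OC)cc1)[C@H](O[Si](CC)(CC)CC)CCCCC | intermediate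
36 | methyl (3R,4R,5E,7S,8S,9R)-3,4-bis(TBSO)-7-hydroxy-8-(PMBO)-9-(TESO)tetradec-5-enoate | COC(=O)C[C@@H](O[Si](C)(C)C(C)(C)C)[C@H](O[Si](C)(C)C(C)(C)C)/C=C/[C@H](O)[C@H](OCc1ccc(OC)cc1)[C@H](O[Si](CC)(CC)CC)CCCCC | intermediate
37 | methyl (3R,4R,5E,7S,8R,9R)-3,4-bis(TBSO)-7,9-dihydroxy-8-(PMBO)tetradec-5-enoate | COC(=O)C[C@@H](O[Si](C)(C)C(C)(C)C)[C@H](O[Si](C)(C)C(C)(C)C)/C=C/[C@H](O)[C@H](OCc1ccc(OC)cc1)[C@H](O)CCCCC | intermediate
38 | (3R,4R,5E,7S,8R,9R)-3,4-bis(TBSO)-7,9-dihydroxy-8-(PMBO)tetradec-5-enoic acid | OC(=O)C[C@@H](O[Si](C)(C)C(C)(C)C)[C@H](O[Si](C)(C)C(C)(C)C)/C=C/[C@H](O)[C@H](OCc1ccc(OC)cc1)[C@H](O)CCCCC | intermediate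
39 | mixed anhydride of 38 with 2,4,6-trichlorobenzoic acid | O=C(OC(=O)c1c(Cl)cc(Cl)cc1Cl)C[C@@H](O[Si](C)(C)C(C)(C)C)[C@H](O[Si](C)(C)C(C)(C)C)/C=C/[C@H](O)[C@H](OCc1ccc(OC)cc1)[C@H](O)CCCCC | intermediate (not isolated)
40 | (3R,4R,5E,7S,8S,9R)-3,4-bis(TBSO)-7-hydroxy-8-(PMBO)tetradec-5-en-9-olide | CCCCC[C@H]1OC(=O)C[C@@H](O[Si](C)(C)C(C)(C)C)[C@H](O[Si](C)(C)C(C)(C)C)/C=C/[C@H](O)[C@@H]1OCc1ccc(OC)cc1 | intermediate
41 | (3R,4R,5S,6R,7R,8S,9R)-5,6-epoxy-3,4-bis(TBSO)-7-hydroxy-8-(PMBO)tetradecan-9-olide | CCCCC[C@H]1OC(=O)C[C@@H](O[Si](C)(C)C(C)(C)C)[C@H](O[Si](C)(C)C(C)(C)C)[C@H]2O[C@@H]2[C@H](O)[C@@H]1OCc1ccc(OC)cc1 | intermediate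
42 | (3R,4R,5S,6S,7R,8R,9R)-5,6-epoxy-3,4,7-tris(TBSO)-8-(PMBO)tetradecan-9-olide | CCCCC[C@H]1OC(=O)C[C@@H](O[Si](C)(C)C(C)(C)C)[C@H](O[Si](C)(C)C(C)(C)C)[C@H]2O[C@@H]2[C@H](O[Si](C)(C)C(C)(C)C)[C@@H]1OCc1ccc(OC)cc1 | intermediate
43 | (3R,4R,5S,6S,7R,8R,9R)-5,6-epoxy-8-hydroxy-3,4,7-tris(TBSO)tetradecan-9-olide | CCCCC[C@H]1OC(=O)C[C@@H](O[Si](C)(C)C(C)(C)C)[C@H](O[Si](C)(C)C(C)(C)C)[C@H]2O[C@@H]2[C@H](O[Si](C)(C)C(C)(C)C)[C@@H]1O | intermediate
44 | mixed anhydride of 31 with 2,4,6-trichlorobenzoic acid | CC[C@@H](C)/C=C(\C)C(=O)OC(=O)c1c(Cl)cc(Cl)cc1Cl | intermediate (not isolated)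
45 | (3R,4R,5S,6S,7S,8R,9R)-8-{[(2E,4R)-2,4-dimethylhex-2-enoyl]oxy}-5,6-epoxy-3,4,7-tris(TBSO)tetradecan-9-olide | CCCCC[C@H]1OC(=O)C[C@@H](O[Si](C)(C)C(C)(C)C)[C@H](O[Si](C)(C)C(C)(C)C)[C@H]2O[C@@H]2[C@H](O[Si](C)(C)C(C)(C)C)[C@@H]1OC(=O)/C(C)=C/[C@H](C)CC | intermediate
46 | (3R,4S,5R,6R,7S,8S,9R)-8-{[(2E,4R)-2,4-dimethylhex-2-enoyl]oxy}-5,6-epoxy-3,4,7-trihydroxytetradecan-9-olide | CCCCC[C@H]1OC(=O)C[C@@H](O)[C@H](O)[C@H]2O[C@@H]2[C@H](O)[C@@H]1OC(=O)/C(C)=C/[C@H](C)CC | target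

**Step count**
Total: 32 steps (fragment A 7, fragment B 9, acid 5, union and endgame 11). Longest linear sequence: 20 steps (steps 8–16, then 22–32).

**Three steps most likely to fail, with fallbacks**

Step 27 (ten-membered macrolactonisation with a free C7 hydroxyl; oligomerisation may win). The fallback sets out from 36 and protects C7 before ring closure. TBSOTf/2,6-lutidine gives the 7-O-TBS ether F1, PPTS/MeOH gives the 9-hydroxy ester F2, and LiOH gives the mono-hydroxy seco acid F3. Yamaguchi lactonisation then gives the fully protected macrolactone F4. DDQ gives the 8-alcohol F5, Yamaguchi esterification with 31 gives the ester F6, and HF·pyridine (no oxirane present yet) gives the alkene triol F7. The Sharpless epoxidation (Ti(OiPr)4, D-(−)-diisopropyl tartrate, t-BuOOH) then becomes the last step and the fallback comes back to the route at 46. The 3,4-diol in F7 may compete for titanium in that final epoxidation.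

Step 28 (Sharpless epoxidation on a conformationally constrained macrocyclic allylic alcohol may be slow or lose face control). The fallback sets out from the acyclic alcohol 36, where the matched epoxidation is well behaved, so the oxirane is formed before the lactone. Ti(OiPr)4/D-(−)-diisopropyl tartrate/t-BuOOH gives the epoxy alcohol F8 and TBSOTf/2,6-lutidine gives the 7-O-TBS ether F9. Pyridine-buffered HF·pyridine removes the TES group to give the 9-hydroxy epoxy ester F10. Me3SnOH (1,2-dichloroethane, 60 °C) gives the epoxy seco acid F11, which is used at once without acidic work-up. Shiina lactonisation (2-methyl-6-nitrobenzoic anhydride, DMAP, Et3N, CH2Cl2, rt, high dilution) closes the ring and the fallback comes back at 42. This order was not chosen for the main route because F10 and F11 can cyclise onto the oxirane (tetrahydrofuran or δ-lactone formation) if they meet acid.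

Step 24 (1,2-chelation must override the Felkin bias on a conjugated enone). The fallback sets out from 35 and uses 1,3-induction instead. PPTS/MeOH removes the TES group to give the β-hydroxy enone F12. A Narasaka–Prasad reduction (Et2BOMe, NaBH4, THF/MeOH, −78 °C) then runs through a six-membered boron chelate in which the pentyl and OPMB groups are both equatorial. Axial hydride delivery gives the 7,9-syn diol, so the fallback comes back to the route at 37.

**Further compounds**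
F1 | step 27 | 7-O-TBS ether of 36 | COC(=O)C[C@@H](O[Si](C)(C)C(C)(C)C)[C@H](O[Si](C)(C)C(C)(C)C)/C=C/[C@H](O[Si](C)(C)C(C)(C)C)[C@H](OCc1ccc(OC)cc1)[C@H](O[Si](CC)(CC)CC)CCCCC
F2 | step 27 | 9-hydroxy ester (TES removed from F1) | COC(=O)C[C@@H](O[Si](C)(C)C(C)(C)C)[C@H](O[Si](C)(C)C(C)(C)C)/C=C/[C@H](O[Si](C)(C)C(C)(C)C)[C@H](OCc1ccc(OC)cc1)[C@H](O)CCCCC
F3 | step 27 | mono-hydroxy seco acid from F2 | OC(=O)C[C@@H](O[Si](C)(C)C(C)(C)C)[C@H](O[Si](C)(C)C(C)(C)C)/C=C/[C@H](O[Si](C)(C)C(C)(C)C)[C@H](OCc1ccc(OC)cc1)[C@H](O)CCCCC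
F4 | step 27 | (5E)-3,4,7-tris(TBSO)-8-(PMBO)tetradec-5-en-9-olide | CCCCC[C@H]1OC(=O)C[C@@H](O[Si](C)(C)C(C)(C)C)[C@H](O[Si](C)(C)C(C)(C)C)/C=C/[C@H](O[Si](C)(C)C(C)(C)C)[C@@H]1OCc1ccc(OC)cc1
F5 | step 27 | (5E)-8-hydroxy-3,4,7-tris(TBSO)tetradec-5-en-9-olide | CCCCC[C@H]1OC(=O)C[C@@H](O[Si](C)(C)C(C)(C)C)[C@H](O[Si](C)(C)C(C)(C)C)/C=C/[C@H](O[Si](C)(C)C(C)(C)C)[C@@H]1O
F6 | step 27 | 8-O-[(2E,4R)-2,4-dimethylhex-2-enoyl] derivative of F5 | CCCCC[C@H]1OC(=O)C[C@@H](O[Si](C)(C)C(C)(C)C)[C@H](O[Si](C)(C)C(C)(C)C)/C=C/[C@H](O[Si](C)(C)C(C)(C)C)[C@@H]1OC(=O)/C(C)=C/[C@H](C)CC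
F7 | step 27 | alkene triol (5,6-deoxy analogue of 46 with a 5E double bond) | CCCCC[C@H]1OC(=O)C[C@@H](O)[C@H](O)/C=C/[C@H](O)[C@@H]1OC(=O)/C(C)=C/[C@H](C)CC
F8 | step 28 | acyclic 5,6-epoxy alcohol from 36 | COC(=O)C[C@@H](O[Si](C)(C)C(C)(C)C)[C@H](O[Si](C)(C)C(C)(C)C)[C@H]1O[C@@H]1[C@H](O)[C@H](OCc1ccc(OC)cc1)[C@H](O[Si](CC)(CC)CC)CCCCC
F9 | step 28 | 7-O-TBS ether of F8 | COC(=O)C[C@@H](O[Si](C)(C)C(C)(C)C)[C@H](O[Si](C)(C)C(C)(C)C)[C@H]1O[C@@H]1[C@H](O[Si](C)(C)C(C)(C)C)[C@H](OCc1ccc(OC)cc1)[C@H](O[Si](CC)(CC)CC)CCCCC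
F10 | step 28 | 9-hydroxy epoxy ester (TES removed from F9) | COC(=O)C[C@@H](O[Si](C)(C)C(C)(C)C)[C@H](O[Si](C)(C)C(C)(C)C)[C@H]1O[C@@H]1[C@H](O[Si](C)(C)C(C)(C)C)[C@H](OCc1ccc(OC)cc1)[C@H](O)CCCCC
F11 | step 28 | epoxy seco acid from F10 | OC(=O)C[C@@H](O[Si](C)(C)C(C)(C)C)[C@H](O[Si](C)(C)C(C)(C)C)[C@H]1O[C@@H]1[C@H](O[Si](C)(C)C(C)(C)C)[C@H](OCc1ccc(OC)cc1)[C@H](O)CCCCC
F12 | step 24 | β-hydroxy enone (TES removed from 35) | COC(=O)C[C@@H](O[Si](C)(C)C(C)(C)C)[C@H](O[Si](C)(C)C(C)(C)C)/C=C/C(=O)[C@H](OCc1ccc(OC)cc1)[C@H](O)CCCCC
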